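The route rests on the O1–C2 bond of ring C, read as a retro-oxa-Michael cut. O1, the phenol oxygen on C8a of ring A, lies β to the C4 ketone through C2–C3. The key step exploits the C3 methylene beside C4 as seat for a temporary tert-butyl ester. This makes the open precursor an alkylidene β-keto ester, an acyclic 2-aroylcinnamate that joins prenylated ring A to the chroman aldehyde. It also gives a bifunctional cinchona thiourea two carbonyls to grip. In one flask O1 closes ring C, the catalyst sets C2 as S, and the ester leaves as isobutene and CO2.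

Key step: step 5

Assumption: 8 is drawn as the E isomer (chroman aryl trans to the ester), and the route is written for the catalyst pseudoenantiomer that leads to 2S.

Step 1
Reactants: 1 methyl 2,4-dihydroxybenzoate; 2 prenyl bromide (1-bromo-3-methylbut-2-ene)
Product: 3 methyl 2,4-dihydroxy-3-(3-methylbut-2-en-1-yl)benzoate
Conditions: KOH (2 equiv), MeOH, 0 °C to rt
Reagents that add atoms: none
Why: Nuclear prenylation (C-alkylation of an ambident resorcinolate): in protic MeOH the phenoxide oxygens are solvated, so the soft allylic bromide should be taken up at C3, the carbon activated by both flanking oxygens, and MeOH as solvent makes ester exchange degenerate.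

Step 2
Reactants: 3 methyl 2,4-dihydroxy-3-(3-methylbut-2-en-1-yl)benzoate
Product: 4 methyl 2-hydroxy-3-(3-methylbut-2-en-1-yl)-4-(triisopropylsilyloxy)benzoate
Conditions: iPr3SiCl, imidazole, DMF, 0 °C to rt
Reagents that add atoms: triisopropylsilyl chloride, CC(C)[Si](Cl)(C(C)C)C(C)C
Why: Chemoselective silyl ether formation: the C2 hydroxyl is tied up in a hydrogen bond to the ester carbonyl and is flanked on both sides, so the bulky silyl chloride should react only at the C4 hydroxyl, which would otherwise neutralize the amine catalyst of step 5.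

Step 3
Reactants: 4 methyl 2-hydroxy-3-(3-methylbut-2-en-1-yl)-4-(triisopropylsilyloxy)benzoate; 5 tert-butyl acetate
Product: 6 tert-butyl 3-[2-hydroxy-3-(3-methylbut-2-en-1-yl)-4-(triisopropylsilyloxy)phenyl]-3-oxopropanoate
Conditions: 5 (4 equiv), LiN(iPr)2 (4 equiv), THF, −78 °C; then 4, −78 to 0 °C; aq NH4Cl
Reagents that add atoms: none
Why: Crossed Claisen condensation: the lithium enolate of 5 does not self-condense at low temperature and is acylated by the methyl ester, the surplus enolate takes up the phenol proton and the acidic methylene proton of 6, and the bulky tert-butyl ester should keep the free phenol from lactonizing to a 4-hydroxycoumarin.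

Step 4
Reactants: 6 tert-butyl 3-[2-hydroxy-3-(3-methylbut-2-en-1-yl)-4-(triisopropylsilyloxy)phenyl]-3-oxopropanoate; 7 2,2-dimethylchroman-6-carbaldehyde
Product: 8 tert-butyl (E)-3-(2,2-dimethylchroman-6-yl)-2-[2-hydroxy-3-(3-methylbut-2-en-1-yl)-4-(triisopropylsilyloxy)benzoyl]prop-2-enoate
Conditions: piperidine (cat.), AcOH (cat.), 4 Å molecular sieves, PhMe, rt
Reagents that add atoms: none
Why: Knoevenagel condensation through the piperidine-derived iminium ion of 7, driven by the sieves; the E isomer, in which the aroyl group twists out of the planar cinnamate, should prevail, and the buffered medium together with the chelated phenol should hold back ring closure.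

Step 5
Reactants: 8 tert-butyl (E)-3-(2,2-dimethylchroman-6-yl)-2-[2-hydroxy-3-(3-methylbut-2-en-1-yl)-4-(triisopropylsilyloxy)benzoyl]prop-2-enoate
Product: 12 (2S)-2-(2,2-dimethylchroman-6-yl)-8-(3-methylbut-2-en-1-yl)-7-(triisopropylsilyloxy)chroman-4-one, via trans tert-butyl ester 9 (not isolated), via bis(trimethylsilyl) derivative 10 (not isolated), via β-keto acid 11 (not isolated)
Conditions: N-[3,5-bis(trifluoromethyl)phenyl]thiourea of 9-amino-9-deoxy-epi-quinidine or 9-amino-9-deoxy-epi-quinine (10 mol %, using the pseudoenantiomer that gives the 2S flavanone), PhMe, −25 °C; then Me3SiOTf, 2,6-lutidine, CH2Cl2, 0 °C to rt; then MeOH, 40 °C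
Reagents that add atoms: none
Why: The thiourea N–H bonds of the catalyst bind the ketone and ester carbonyls of 8 while its quinuclidine nitrogen takes the proton of the C8a hydroxyl, so that O1 adds to C2 in an intramolecular oxa-Michael addition and the enol is protonated to trans ester 9; Me3SiOTf/2,6-lutidine then turns the tert-butyl ester into silyl ester 10 with loss of isobutene, and methanolysis frees β-keto acid 11, which loses CO2 through its neutral enol. The closest known reaction type is the bifunctional thiourea-catalysed enantioselective cyclization of 2-hydroxyaryl alkylidene β-keto esters to flavanones with decarboxylation in the same flask, the usual hot sulfonic acid being replaced here by the known silylative tert-butyl ester cleavage in order to spare the prenyl alkene. Ring C closes in the 6-endo-trig mode through the O1–C2 bond. C2 is the only lasting stereocentre and is controlled by the catalyst alone, whose pocket should present one face of the E alkene to O1 and give 2S, whereas C3 is set trans by thermodynamic protonation and is erased on decarboxylation. The step needs the catalysed closure to outrun both the uncatalysed closure and the reverse reaction: low temperature, the non-polar solvent, the bulky ester and the chelated phenol suppress the background, the silyl group on O7 keeps the acidic para phenol from neutralizing the amine, and the second carbonyl makes the addition downhill so that 9 should not reopen before the ester is removed.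

Step 6
Reactants: 12 (2S)-2-(2,2-dimethylchroman-6-yl)-8-(3-methylbut-2-en-1-yl)-7-(triisopropylsilyloxy)chroman-4-one
Product: 13 Euchrenone a17 [(2S)-2-(2,2-dimethylchroman-6-yl)-7-hydroxy-8-(3-methylbut-2-en-1-yl)chroman-4-one]
Conditions: Bu4NF, AcOH (1:1), THF, 0 °C
Reagents that add atoms: none
Why: Fluoride-induced cleavage of the aryl silyl ether, buffered with AcOH so that no free phenoxide or enolate can reopen ring C by a retro-oxa-Michael reaction, which should keep C2 intact and leave the prenyl group untouched.

Compound list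
1 | methyl 2,4-dihydroxybenzoate | COC(=O)c1ccc(O)cc1O | starting material
2 | prenyl bromide (1-bromo-3-methylbut-2-ene) | CC(C)=CCBr | starting material
3 | methyl 2,4-dihydroxy-3-(3-methylbut-2-en-1-yl)benzoate | COC(=O)c1ccc(O)c(CC=C(C)C)c1O | intermediate
4 | methyl 2-hydroxy-3-(3-methylbut-2-en-1-yl)-4-(triisopropylsilyloxy)benzoate | COC(=O)c1ccc(O[Si](C(C)C)(C(C)C)C(C)C)c(CC=C(C)C)c1O | intermediate
5 | tert-butyl acetate | CC(=O)OC(C)(C)C | starting material
6 | tert-butyl 3-[2-hydroxy-3-(3-methylbut-2-en-1-yl)-4-(triisopropylsilyloxy)phenyl]-3-oxopropanoate | CC(C)(C)OC(=O)CC(=O)c1ccc(O[Si](C(C)C)(C(C)C)C(C)C)c(CC=C(C)C)c1O | intermediate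
7 | 2,2-dimethylchroman-6-carbaldehyde | O=Cc1ccc2c(c1)CCC(C)(C)O2 | starting material
8 | tert-butyl (E)-3-(2,2-dimethylchroman-6-yl)-2-[2-hydroxy-3-(3-methylbut-2-en-1-yl)-4-(triisopropylsilyloxy)benzoyl]prop-2-enoate | CC(C)(C)OC(=O)/C(=C/c1ccc2c(c1)CCC(C)(C)O2)C(=O)c1ccc(O[Si](C(C)C)(C(C)C)C(C)C)c(CC=C(C)C)c1O | intermediate
9 | tert-butyl (2S,3R)-2-(2,2-dimethylchroman-6-yl)-8-(3-methylbut-2-en-1-yl)-4-oxo-7-(triisopropylsilyloxy)chroman-3-carboxylate (2,3-trans, not isolated) | CC(C)=CCc1c(O[Si](C(C)C)(C(C)C)C(C)C)ccc2c1O[C@H](c1ccc3c(c1)CCC(C)(C)O3)[C@@H](C(=O)OC(C)(C)C)C2=O | intermediate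
10 | trimethylsilyl (2R)-2-(2,2-dimethylchroman-6-yl)-8-(3-methylbut-2-en-1-yl)-7-(triisopropylsilyloxy)-4-(trimethylsilyloxy)-2H-chromene-3-carboxylate (descriptor changes, geometry at C2 as in 9; not isolated) | CC(C)=CCc1c(O[Si](C(C)C)(C(C)C)C(C)C)ccc2c1O[C@H](c1ccc3c(c1)CCC(C)(C)O3)C(C(=O)O[Si](C)(C)C)=C2O[Si](C)(C)C | intermediate
11 | (2S,3R)-2-(2,2-dimethylchroman-6-yl)-8-(3-methylbut-2-en-1-yl)-4-oxo-7-(triisopropylsilyloxy)chroman-3-carboxylic acid (not isolated) | CC(C)=CCc1c(O[Si](C(C)C)(C(C)C)C(C)C)ccc2c1O[C@H](c1ccc3c(c1)CCC(C)(C)O3)[C@@H](C(=O)O)C2=O | intermediate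
12 | (2S)-2-(2,2-dimethylchroman-6-yl)-8-(3-methylbut-2-en-1-yl)-7-(triisopropylsilyloxy)chroman-4-one | CC(C)=CCc1c(O[Si](C(C)C)(C(C)C)C(C)C)ccc2c1O[C@H](c1ccc3c(c1)CCC(C)(C)O3)CC2=O | intermediate
13 | Euchrenone a17, (2S)-2-(2,2-dimethylchroman-6-yl)-7-hydroxy-8-(3-methylbut-2-en-1-yl)chroman-4-one | CC(C)=CCc1c(O)ccc2c1O[C@H](c1ccc3c(c1)CCC(C)(C)O3)CC2=O | target

Total step count: 6. Longest linear sequence: 6 steps (1 to 13).

Steps most likely to fail

Step 5 (key step): the closure may run with poor facial selectivity, because the prenyl group next to O1 crowds the catalyst. Ester 9 may also reopen before it is decarboxylated, so that the enantiomeric purity erodes. The fallback replaces asymmetric catalysis by resolution; it sets out from 8 and comes back at 12.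
- Ring closure of 8 with catalytic Et3N in PhMe gives the racemic trans tert-butyl ester F1.
- The silylative ester cleavage and decarboxylation of step 5 turn it into the racemic silyl-protected flavanone F2.
- A kinetic resolution follows, by asymmetric transfer hydrogenation with RuCl(p-cymene)[(R,R)-TsDPEN] and HCO2H/Et3N in CH2Cl2 at rt, stopped near half conversion.
- This should reduce the matched 2R enantiomer to the cis-(2R,4R)-flavan-4-ol F3 and leave the 2S ketone, which is 12, to be separated by chromatography.

Step 1: the alkylation may spread over O4, C5 and C3 and may run on to dialkylation, so that little of the C3 isomer is obtained. The fallback replaces direct C-alkylation by an oxygen-to-carbon transfer; it sets out from 1 and comes back at 3.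
- Alkylation of the unchelated C4 hydroxyl of 1 with 3-chloro-3-methylbut-1-yne (K2CO3, KI, acetone, reflux) gives the 1,1-dimethylpropargyl ether F4.
- Semihydrogenation (H2, Pd/CaCO3 poisoned with Pb(OAc)2, quinoline, EtOAc, rt) gives the 1,1-dimethylallyl ether F5.
- An aromatic Claisen rearrangement (xylene, 130 °C) then carries the five-carbon unit to C3 with allyl inversion. The bond fixation of the chelated salicylate directs the shift between the two oxygens.

Step 4: the amine may trigger premature, non-selective ring closure of 8, or the condensation with the electron-rich aldehyde may stall at room temperature. The fallback masks O1 during the fragment union; it sets out from 4 and comes back at 8.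
- Allylation of 4 (NaH, allyl bromide, DMF, 0 °C) gives the O-allyl benzoate F6.
- The crossed Claisen condensation with 5 and LiN(iPr)2 gives the O-allyl β-keto ester F7.
- A Knoevenagel condensation with 7 can now be forced (piperidine, AcOH, PhMe, reflux, Dean–Stark trap) without any ring closure and gives the O-allyl alkylidene F8.
- Deallylation with Pd(PPh3)4 (a zerovalent palladium complex) and the weakly basic scavenger N-methylaniline in THF at rt frees the phenol as 8.

Further compounds
F1 | step 5 | racemic trans tert-butyl 2-(2,2-dimethylchroman-6-yl)-8-(3-methylbut-2-en-1-yl)-4-oxo-7-(triisopropylsilyloxy)chroman-3-carboxylate | CC(C)=CCc1c(O[Si](C(C)C)(C(C)C)C(C)C)ccc2c1OC(c1ccc3c(c1)CCC(C)(C)O3)C(C(=O)OC(C)(C)C)C2=O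
F2 | step 5 | racemic 2-(2,2-dimethylchroman-6-yl)-8-(3-methylbut-2-en-1-yl)-7-(triisopropylsilyloxy)chroman-4-one | CC(C)=CCc1c(O[Si](C(C)C)(C(C)C)C(C)C)ccc2c1OC(c1ccc3c(c1)CCC(C)(C)O3)CC2=O
F3 | step 5 | (2R,4R)-2-(2,2-dimethylchroman-6-yl)-8-(3-methylbut-2-en-1-yl)-7-(triisopropylsilyloxy)chroman-4-ol | CC(C)=CCc1c(O[Si](C(C)C)(C(C)C)C(C)C)ccc2c1O[C@@H](c1ccc3c(c1)CCC(C)(C)O3)C[C@H]2O
F4 | step 1 | methyl 2-hydroxy-4-[(2-methylbut-3-yn-2-yl)oxy]benzoate | COC(=O)c1ccc(OC(C)(C)C#C)cc1O
F5 | step 1 | methyl 2-hydroxy-4-[(2-methylbut-3-en-2-yl)oxy]benzoate | COC(=O)c1ccc(OC(C)(C)C=C)cc1O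
F6 | step 4 | methyl 2-(allyloxy)-3-(3-methylbut-2-en-1-yl)-4-(triisopropylsilyloxy)benzoate | COC(=O)c1ccc(O[Si](C(C)C)(C(C)C)C(C)C)c(CC=C(C)C)c1OCC=C
F7 | step 4 | tert-butyl 3-[2-(allyloxy)-3-(3-methylbut-2-en-1-yl)-4-(triisopropylsilyloxy)phenyl]-3-oxopropanoate | CC(C)(C)OC(=O)CC(=O)c1ccc(O[Si](C(C)C)(C(C)C)C(C)C)c(CC=C(C)C)c1OCC=C
F8 | step 4 | tert-butyl (E)-2-[2-(allyloxy)-3-(3-methylbut-2-en-1-yl)-4-(triisopropylsilyloxy)benzoyl]-3-(2,2-dimethylchroman-6-yl)prop-2-enoate | CC(C)(C)OC(=O)/C(=C/c1ccc2c(c1)CCC(C)(C)O2)C(=O)c1ccc(O[Si](C(C)C)(C(C)C)C(C)C)c(CC=C(C)C)c1OCC=C
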